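## Retrosynthetic overview

1. Target 20 ⇐ 19 (two O‑benzyl groups removed) ⇐ [4+2]: the pyran ring of the isobutyryl half (ring B: O1, C2, C3, C4, C4a, C8a) is cut at O1–C2 and C3–C4 into isobutylene and the o‑quinone methide O1=C8a–C4a=C4H2, released anodically from the arylthiomethyl phenol 16.
2. Enabling feature: in ring B the ether oxygen O1 on C8a is ortho to the benzylic C4 on C4a, and C2 carries two methyl groups, which is an o‑quinone methide/isobutylene pattern. The other oxygen ortho to C4a (on C5) is kept as a benzyl ether, so only O1 can close.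
3. 16 ⇐ catalytic enantioselective Friedel–Crafts addition of ring‑B phenol 14 to the ring‑A o‑quinone methide 15 (from sulfone 9). This bond sets the bridging stereocentre while the two aryl groups are still very different.
4. 9 and 14 ⇐ phloroglucinol by Friedel–Crafts acylation, para‑selective O‑benzylation, then isoprene annulation (ring A) or arylthiomethylation (ring B).
5. Ring order: both benzene rings come from phloroglucinol; pyran of the 2‑methylbutanoyl half in step 3; pyran of the isobutyryl half last, in step 9.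

Key step: step 9

Remark on the chemistry: (R)‑2‑methylbutanoic acid 2 and 6‑methylheptanal 8 are taken as purchasable. From step 8 on the bridging carbon keeps one spatial arrangement, but its CIP letter reads S in 16 and 18 (the CH2S branch raises the priority of ring B) and R in 19 and 20.

## Route

Step 1
Reactants: 1 phloroglucinol (benzene‑1,3,5‑triol); 2 (R)‑2‑methylbutanoic acid
Product: 4 (2R)‑2‑methyl‑1‑(2,4,6‑trihydroxyphenyl)butan‑1‑one, via (R)‑2‑methylbutanoyl chloride 3 (not isolated)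
Conditions: (COCl)2, cat. DMF, CH2Cl2, 0 °C→rt; then 1, AlCl3 (3.5 equiv), CH2Cl2/PhNO2, 0 °C→rt; aq. HCl
Reagents that add atoms: none
Why: Acid chloride formation followed by Friedel–Crafts C‑acylation of the threefold activated arene should stop at mono‑acylation because the acyl group deactivates the ring; the α‑stereocentre is carried over from 2, and base‑free, cold conditions are kept to avoid ketene or enol formation.

Step 2
Reactants: 4 (2R)‑2‑methyl‑1‑(2,4,6‑trihydroxyphenyl)butan‑1‑one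
Product: 5 (2R)‑1‑[4‑(benzyloxy)‑2,6‑dihydroxyphenyl]‑2‑methylbutan‑1‑one
Conditions: BnBr (1.0 equiv), K2CO3 (1.05 equiv), DMF, 0 °C→rt
Reagents that add atoms: benzyl bromide BrCc1ccccc1
Why: Williamson etherification should take the 4‑OH selectively, since it is the most acidic hydroxyl and the only one not chelated to the ketone; the weak base does not touch the hindered α‑centre.

Step 3
Reactants: 5 (2R)‑1‑[4‑(benzyloxy)‑2,6‑dihydroxyphenyl]‑2‑methylbutan‑1‑one; 6 isoprene
Product: 7 (2R)‑1‑[5‑(benzyloxy)‑7‑hydroxy‑2,2‑dimethyl‑3,4‑dihydro‑2H‑chromen‑8‑yl]‑2‑methylbutan‑1‑one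
Conditions: 6 (1.1 equiv), Amberlyst 15, THF/heptane, 60 °C
Reagents that add atoms: none
Why: Acid‑catalysed Friedel–Crafts prenylation at one of the two equivalent ring CH positions followed by Markovnikov hydroalkoxylation (formal [3+3] chroman annulation) can close only onto the 2‑OH because the 4‑oxygen is benzylated, which places the acyl group at C8; limiting isoprene suppresses a second annulation.

Step 4
Reactants: 7 (2R)‑1‑[5‑(benzyloxy)‑7‑hydroxy‑2,2‑dimethyl‑3,4‑dihydro‑2H‑chromen‑8‑yl]‑2‑methylbutan‑1‑one; 8 6‑methylheptanal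
Product: 9 (2R)‑1‑[5‑(benzyloxy)‑7‑hydroxy‑2,2‑dimethyl‑6‑[6‑methyl‑1‑(4‑methylbenzenesulfonyl)heptyl]‑3,4‑dihydro‑2H‑chromen‑8‑yl]‑2‑methylbutan‑1‑one (both epimers at the sulfonyl‑bearing carbon)
Conditions: 8 (1.5 equiv), TolSO2H (2 equiv), HCO2H/CH2Cl2, rt
Reagents that add atoms: p‑toluenesulfinic acid Cc1ccc(cc1)S(=O)O
Why: Three‑component sulfonylalkylation (Friedel–Crafts hydroxyalkylation at the only free ring carbon C6, then S‑capture of the benzylic cation/o‑quinone methide by sulfinate) should give a stable latent o‑quinone methide; the new carbon forms as both epimers, which does not matter because it becomes sp2 in step 8.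

Step 5
Reactants: 1 phloroglucinol; 10 isobutyryl chloride (2‑methylpropanoyl chloride)
Product: 11 2‑methyl‑1‑(2,4,6‑trihydroxyphenyl)propan‑1‑one
Conditions: AlCl3 (3.5 equiv), CH2Cl2/PhNO2, 0 °C→rt; aq. HCl
Reagents that add atoms: none
Why: Friedel–Crafts C‑acylation of phloroglucinol should stop at the mono‑ketone because the first acyl group deactivates the ring.

Step 6
Reactants: 11 2‑methyl‑1‑(2,4,6‑trihydroxyphenyl)propan‑1‑one
Product: 12 1‑[4‑(benzyloxy)‑2,6‑dihydroxyphenyl]‑2‑methylpropan‑1‑one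
Conditions: BnBr (1.0 equiv), K2CO3 (1.05 equiv), DMF, 0 °C→rt
Reagents that add atoms: benzyl bromide BrCc1ccccc1
Why: Williamson etherification should again take the non‑chelated, most acidic 4‑OH, as in step 2.

Step 7
Reactants: 12 1‑[4‑(benzyloxy)‑2,6‑dihydroxyphenyl]‑2‑methylpropan‑1‑one; 13 formaldehyde
Product: 14 1‑[4‑(benzyloxy)‑2,6‑dihydroxy‑3‑{[(4‑methoxyphenyl)sulfanyl]methyl}phenyl]‑2‑methylpropan‑1‑one
Conditions: 37% aq. CH2O (0.6 equiv), 4‑MeOC6H4SH (1.5 equiv), Et3N (0.2 equiv), EtOH, 60 °C; unreacted 12 recovered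
Reagents that add atoms: 4‑methoxybenzenethiol COc1ccc(S)cc1
Why: Phenol arylthiomethylation (hydroxymethylation, dehydration to the o‑quinone methide, thia‑Michael addition) should give mainly the mono‑adduct at one of the two equivalent positions when formaldehyde is limiting and the thiol is in excess.

Step 8
Reactants: 9 ring‑A sulfone (latent o‑quinone methide); 14 ring‑B arylthiomethyl phenol
Product: 16 (2R)‑1‑[5‑(benzyloxy)‑6‑[(1S)‑1‑[2‑(benzyloxy)‑4,6‑dihydroxy‑3‑{[(4‑methoxyphenyl)sulfanyl]methyl}‑5‑(2‑methylpropanoyl)phenyl]‑6‑methylheptyl]‑7‑hydroxy‑2,2‑dimethyl‑3,4‑dihydro‑2H‑chromen‑8‑yl]‑2‑methylbutan‑1‑one, via ring‑A o‑quinone methide 15 (not isolated)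
Conditions: quinine‑derived 3,5‑bis(trifluoromethyl)phenyl squaramide (10 mol %), 5% aq. Na2CO3 (1.5 equiv), CH2Cl2, 0 °C
Reagents that add atoms: none
Why: Carbonate should trigger 1,4‑elimination of sulfinate from the phenoxide of 9 to give 15, to which 14 adds through its only free ring carbon (organocatalytic enantioselective Friedel–Crafts‑type 1,4‑addition of phenols to in situ o‑quinone methides); the bridging stereocentre is set by the bifunctional catalyst (squaramide N–H bonds to the dienone oxygen, quinuclidinium pairs with the phenoxide), and the catalyst series (quinine‑ or quinidine‑derived) is chosen so that the arrangement drawn in 16 forms.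

Step 9
Reactants: 16 coupled ring‑B arylthiomethyl phenol; 17 isobutylene (2‑methylpropene)
Product: 19 1‑[5‑(benzyloxy)‑6‑[(1R)‑1‑{5‑(benzyloxy)‑7‑hydroxy‑2,2‑dimethyl‑8‑[(2R)‑2‑methylbutanoyl]‑3,4‑dihydro‑2H‑chromen‑6‑yl}‑6‑methylheptyl]‑7‑hydroxy‑2,2‑dimethyl‑3,4‑dihydro‑2H‑chromen‑8‑yl]‑2‑methylpropan‑1‑one, via ring‑B o‑quinone methide 18 (not isolated)
Conditions: glassy‑carbon anode, Pt cathode, undivided cell, 1.0 M LiClO4/MeNO2, AcOH (1 equiv), 17 (ca. 20 equiv, condensed in), +1.1 V vs Ag/AgCl (ca. 1.2 F/mol), −10 °C→0 °C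
Reagents that add atoms: none
Why: Anodic one‑electron oxidation at the 4‑methoxyphenylthio group (the most easily oxidised site, below the acyl‑deactivated, non‑ionised phenol rings) is followed by mesolytic C–S cleavage with loss of the ortho‑OH proton, releasing ring‑B o‑quinone methide 18 (O=C8a–C4a=C4H2) in a neutral, cold medium. 18 is an acyl‑activated, electron‑poor heterodiene and should add isobutylene in an inverse‑electron‑demand hetero‑Diels–Alder reaction, helped by the polar Li+ medium and driven by re‑aromatisation. The closest known reaction type is the electro‑oxidative generation of o‑quinone methides from o‑(arylthiomethyl)phenols in LiClO4/MeNO2 and their [4+2] capture by unactivated alkenes to give chromans. The pyran ring closes by this intermolecular [4+2] (O1, C8a, C4a, C4 from 18; C2 and C3 from 17), forming C4–C3 and O1–C2 in one event. No new stereocentre arises, and the bridging centre, which acid or base would scramble by retro‑Friedel–Crafts/o‑quinone methide exchange, should survive because neither is present. The step needs the right orientation, secured by polarity (the CH2 terminus of 17 bonds to the methide carbon and O1 to the tertiary carbon, hence 2,2‑dimethyl), and closure through the acyl‑side oxygen only, secured by the benzyl ether on the other oxygen ortho to C4a.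

Step 10
Reactants: 19 bis‑benzyl ether of the target
Product: 20 1‑[6‑[(1R)‑1‑{5,7‑dihydroxy‑2,2‑dimethyl‑8‑[(2R)‑2‑methylbutanoyl]‑3,4‑dihydro‑2H‑chromen‑6‑yl}‑6‑methylheptyl]‑5,7‑dihydroxy‑2,2‑dimethyl‑3,4‑dihydro‑2H‑chromen‑8‑yl]‑2‑methylpropan‑1‑one (CNP0287681.1)
Conditions: H2 (1 atm), Pd(OH)2/C, EtOAc/EtOH, rt
Reagents that add atoms: none
Why: Hydrogenolysis of the two aryl benzyl ethers under neutral conditions should leave the hindered, chelated aryl ketones and the diarylmethine untouched, so both stereocentres are retained.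

## Compound list

1 | phloroglucinol (benzene‑1,3,5‑triol) | Oc1cc(O)cc(O)c1 | starting material
2 | (R)‑2‑methylbutanoic acid | CC[C@@H](C)C(=O)O | starting material
3 | (R)‑2‑methylbutanoyl chloride | CC[C@@H](C)C(=O)Cl | intermediate (not isolated)
4 | (2R)‑2‑methyl‑1‑(2,4,6‑trihydroxyphenyl)butan‑1‑one | CC[C@@H](C)C(=O)c1c(O)cc(O)cc1O | intermediate
5 | (2R)‑1‑[4‑(benzyloxy)‑2,6‑dihydroxyphenyl]‑2‑methylbutan‑1‑one | CC[C@@H](C)C(=O)c1c(O)cc(OCc2ccccc2)cc1O | intermediate
6 | isoprene (2‑methylbuta‑1,3‑diene) | C=CC(C)=C | starting material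
7 | (2R)‑1‑[5‑(benzyloxy)‑7‑hydroxy‑2,2‑dimethyl‑3,4‑dihydro‑2H‑chromen‑8‑yl]‑2‑methylbutan‑1‑one | CC[C@@H](C)C(=O)c1c(O)cc(OCc3ccccc3)c2c1OC(C)(C)CC2 | intermediate
8 | 6‑methylheptanal | CC(C)CCCCC=O | starting material
9 | (2R)‑1‑[5‑(benzyloxy)‑7‑hydroxy‑2,2‑dimethyl‑6‑[6‑methyl‑1‑(4‑methylbenzenesulfonyl)heptyl]‑3,4‑dihydro‑2H‑chromen‑8‑yl]‑2‑methylbutan‑1‑one (both epimers at the sulfonyl‑bearing carbon) | CC[C@@H](C)C(=O)c1c(O)c(C(CCCCC(C)C)S(=O)(=O)c3ccc(C)cc3)c(OCc3ccccc3)c2c1OC(C)(C)CC2 | intermediate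
10 | isobutyryl chloride (2‑methylpropanoyl chloride) | CC(C)C(=O)Cl | starting material
11 | 2‑methyl‑1‑(2,4,6‑trihydroxyphenyl)propan‑1‑one | CC(C)C(=O)c1c(O)cc(O)cc1O | intermediate
12 | 1‑[4‑(benzyloxy)‑2,6‑dihydroxyphenyl]‑2‑methylpropan‑1‑one | CC(C)C(=O)c1c(O)cc(OCc2ccccc2)cc1O | intermediate
13 | formaldehyde (used as formalin) | C=O | starting material
14 | 1‑[4‑(benzyloxy)‑2,6‑dihydroxy‑3‑{[(4‑methoxyphenyl)sulfanyl]methyl}phenyl]‑2‑methylpropan‑1‑one | CC(C)C(=O)c1c(O)cc(OCc2ccccc2)c(CSc2ccc(OC)cc2)c1O | intermediate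
15 | ring‑A o‑quinone methide: 5‑(benzyloxy)‑2,2‑dimethyl‑8‑[(2R)‑2‑methylbutanoyl]‑6‑(6‑methylheptylidene)‑3,4‑dihydro‑2H‑chromen‑7(6H)‑one (alkene geometry not fixed) | CC[C@@H](C)C(=O)C1=C2OC(C)(C)CCC2=C(OCc2ccccc2)C(=CCCCCC(C)C)C1=O | intermediate (not isolated)
16 | (2R)‑1‑[5‑(benzyloxy)‑6‑[(1S)‑1‑[2‑(benzyloxy)‑4,6‑dihydroxy‑3‑{[(4‑methoxyphenyl)sulfanyl]methyl}‑5‑(2‑methylpropanoyl)phenyl]‑6‑methylheptyl]‑7‑hydroxy‑2,2‑dimethyl‑3,4‑dihydro‑2H‑chromen‑8‑yl]‑2‑methylbutan‑1‑one | CC[C@@H](C)C(=O)c1c(O)c([C@H](CCCCC(C)C)c2c(OCc3ccccc3)c(CSc3ccc(OC)cc3)c(O)c(C(=O)C(C)C)c2O)c(OCc2ccccc2)c2c1OC(C)(C)CC2 | intermediate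
17 | isobutylene (2‑methylpropene) | CC(C)=C | starting material
18 | ring‑B o‑quinone methide: 5‑(benzyloxy)‑4‑[(1S)‑1‑{5‑(benzyloxy)‑7‑hydroxy‑2,2‑dimethyl‑8‑[(2R)‑2‑methylbutanoyl]‑3,4‑dihydro‑2H‑chromen‑6‑yl}‑6‑methylheptyl]‑3‑hydroxy‑6‑methylidene‑2‑(2‑methylpropanoyl)cyclohexa‑2,4‑dien‑1‑one | CC[C@@H](C)C(=O)c1c(O)c([C@H](CCCCC(C)C)C2=C(OCc3ccccc3)C(=C)C(=O)C(C(=O)C(C)C)=C2O)c(OCc2ccccc2)c2c1OC(C)(C)CC2 | intermediate (not isolated)
19 | 1‑[5‑(benzyloxy)‑6‑[(1R)‑1‑{5‑(benzyloxy)‑7‑hydroxy‑2,2‑dimethyl‑8‑[(2R)‑2‑methylbutanoyl]‑3,4‑dihydro‑2H‑chromen‑6‑yl}‑6‑methylheptyl]‑7‑hydroxy‑2,2‑dimethyl‑3,4‑dihydro‑2H‑chromen‑8‑yl]‑2‑methylpropan‑1‑one | CC[C@@H](C)C(=O)c1c(O)c([C@H](CCCCC(C)C)c2c(OCc4ccccc4)c3c(c(C(=O)C(C)C)c2O)OC(C)(C)CC3)c(OCc2ccccc2)c2c1OC(C)(C)CC2 | intermediate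
20 | 1‑[6‑[(1R)‑1‑{5,7‑dihydroxy‑2,2‑dimethyl‑8‑[(2R)‑2‑methylbutanoyl]‑3,4‑dihydro‑2H‑chromen‑6‑yl}‑6‑methylheptyl]‑5,7‑dihydroxy‑2,2‑dimethyl‑3,4‑dihydro‑2H‑chromen‑8‑yl]‑2‑methylpropan‑1‑one | CC[C@@H](C)C(=O)c1c(O)c([C@H](CCCCC(C)C)c2c(O)c3c(c(C(=O)C(C)C)c2O)OC(C)(C)CC3)c(O)c2c1OC(C)(C)CC2 | target

## Step count and risks

Total steps: 10. Longest linear sequence: 7 steps (1, 2, 3, 4, 8, 9, 10).

Steps most likely to fail:

1. Step 8. The catalyst may discriminate poorly between the two faces of a hindered, alkyl‑substituted o‑quinone methide whose alkylidene geometry is not fixed, giving a low ratio of bridge epimers. Fallback: setting out from 9 and 14, the coupling is run with achiral base only (aq. Na2CO3, Bu4NBr, CH2Cl2, rt). This should give 16 together with its (1R)‑bridge epimer F1. Because of the (R)‑acyl centre the two are diastereomers and are separated by preparative HPLC on a polysaccharide chiral stationary phase. F1 is returned to the equilibrium mixture by base‑induced retro‑1,4‑addition/re‑addition (DBU, PhMe, 60 °C) and separated again. The route is rejoined at 16.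

2. Step 9. Anodic oxidation of the phenolic rings, or acid‑initiated oligomerisation of isobutylene, may compete with clean C–S cleavage and cycloaddition. Fallback: setting out from 9, the step‑8 coupling is run with 12 (threefold excess, to suppress double alkylation) in place of 14. This should give the sulfide‑free diaryl compound F2, whose ring B has one free CH flanked by the benzyl ether and the acyl‑side OH. Acid‑catalysed Friedel–Crafts prenylation and hydroalkoxylation with isoprene 6 (Amberlyst 15, THF/heptane, 50 °C, as in step 3) then closes the pyran through the only free neighbouring OH. The route is rejoined at 19.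

3. Step 4. A second arylation of the benzylic cation by 7 (symmetrical bis‑arene formation) may outrun sulfinate capture, and the sulfone may re‑ionise in acid. Fallback: setting out from 7 and 8, condensation with phenylboronic acid (cat. EtCO2H, PhMe, reflux, Dean–Stark) should give the cyclic phenylboronate F3. Here boron ties the benzylic oxygen to the 7‑oxygen in a temporary 1,3,2‑dioxaborin ring, so a second arylation cannot occur. Opening with TolSO2H (HCO2H/CH2Cl2, rt) by S‑alkylation at the benzylic carbon rejoins the route at 9.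

## Further compounds

F1 | step 8 | (2R)‑1‑[5‑(benzyloxy)‑6‑[(1R)‑1‑[2‑(benzyloxy)‑4,6‑dihydroxy‑3‑{[(4‑methoxyphenyl)sulfanyl]methyl}‑5‑(2‑methylpropanoyl)phenyl]‑6‑methylheptyl]‑7‑hydroxy‑2,2‑dimethyl‑3,4‑dihydro‑2H‑chromen‑8‑yl]‑2‑methylbutan‑1‑one (bridge epimer of 16) | CC[C@@H](C)C(=O)c1c(O)c([C@@H](CCCCC(C)C)c2c(OCc3ccccc3)c(CSc3ccc(OC)cc3)c(O)c(C(=O)C(C)C)c2O)c(OCc2ccccc2)c2c1OC(C)(C)CC2
F2 | step 9 | (2R)‑1‑[5‑(benzyloxy)‑6‑[(1R)‑1‑[6‑(benzyloxy)‑2,4‑dihydroxy‑3‑(2‑methylpropanoyl)phenyl]‑6‑methylheptyl]‑7‑hydroxy‑2,2‑dimethyl‑3,4‑dihydro‑2H‑chromen‑8‑yl]‑2‑methylbutan‑1‑one | CC[C@@H](C)C(=O)c1c(O)c([C@H](CCCCC(C)C)c2c(OCc3ccccc3)cc(O)c(C(=O)C(C)C)c2O)c(OCc2ccccc2)c2c1OC(C)(C)CC2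
F3 | step 4 | cyclic phenylboronate of (2R)‑1‑[5‑(benzyloxy)‑7‑hydroxy‑6‑(1‑hydroxy‑6‑methylheptyl)‑2,2‑dimethyl‑3,4‑dihydro‑2H‑chromen‑8‑yl]‑2‑methylbutan‑1‑one (boron bridges the 7‑oxygen and the benzylic oxygen; both epimers at the benzylic carbon) | CC[C@@H](C)C(=O)c1c2OB(c3ccccc3)OC(CCCCC(C)C)c2c(OCc2ccccc2)c2c1OC(C)(C)CC2
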